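Kolanone's single stereocentre is the quaternary ring carbon C1 of the cyclohexenedione ring, which carries the CH2 groups of a prenyl and a geranyl arm and lies between the ring carbonyl carbons C2 and C6. C1 is therefore traced back to the central carbon of a 2,2-dimethylmalonic ester amide: its two enantiotopic methyl groups become the two allylic CH2 groups, its amide carbon becomes C2 and its ester carbon C6. The key step alkenylates one methyl C–H bond under chiral palladium catalysis, forming the prenyl CH2–CH bond and making C1 stereogenic in one operation. Its precursor is the achiral methyl malonamate with an acidic polyfluoroaryl amide as directing group.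

Key step: step 4

Remarks and assumptions on the chemistry:
- Ring numbering: C1 is the quaternary carbon, C2 the carbonyl carbon next to the prenyl-bearing C3, C4 the enol carbon, C5 the benzoyl-bearing carbon and C6 the second carbonyl carbon. The target is drawn as one enol tautomer of a 2-acylcyclohexane-1,3,5-trione, in which C1 is R.
- Stereochemical bookkeeping: the (S)-configured product of the key step leads to (R)-C1 only if the amide carbonyl carbon ends as C2 and the ester carbonyl carbon as C6. The end game enforces this order, and no symmetrical malonyl intermediate (diacid, anhydride, malonimide) is passed, since that would erase the stereocentre.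
- Ligand: the acetyl-protected aminomethyl oxazoline N-[(1S)-1-[(4S)-4-benzyl-4,5-dihydro-1,3-oxazol-2-yl]-2,2-dimethylpropyl]acetamide or its mirror image. Assumption: the sense of induction cannot be predicted safely for a substrate with a fully substituted α-carbon, so "ligand A" stands for the enantiomer that gives the (S)-product in step 4 and "ent-A" for its mirror image.

Step 1
Reactants: 1 dimethyl 2,2-dimethylmalonate
Product: 2 3-methoxy-2,2-dimethyl-3-oxopropanoic acid
Conditions: KOH (1.0 equiv), MeOH, 23 °C; then aq HCl
Reagents that add atoms: potassium hydroxide, [K+].[OH-]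
Why: Mono-saponification of a symmetrical diester should stop at the half-ester because the carboxylate formed shields the second, neopentyl-type ester from hydroxide.

Step 2
Reactants: 2 3-methoxy-2,2-dimethyl-3-oxopropanoic acid; 3 2,3,5,6-tetrafluoro-4-(trifluoromethyl)aniline
Product: 5 methyl 2,2-dimethyl-3-oxo-3-[2,3,5,6-tetrafluoro-4-(trifluoromethyl)anilino]propanoate, via half-ester acid chloride 4 (not isolated)
Conditions: (COCl)2, cat. DMF, CH2Cl2, 0 → 23 °C; concentrate; 3, toluene, 110 °C
Reagents that add atoms: none
Why: Acid chloride formation followed by acylation of the weakly nucleophilic polyfluoroaniline in hot toluene is a standard amide synthesis, and the quaternary α-carbon rules out ketene formation.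

Step 3
Reactants: 6 1-bromo-2-methylprop-1-ene
Product: 7 1-iodo-2-methylprop-1-ene
Conditions: NaI (2 equiv), CuI (5 mol%), trans-N,N'-dimethylcyclohexane-1,2-diamine (10 mol%), n-BuOH, 120 °C, sealed tube
Reagents that add atoms: sodium iodide, [Na+].[I-]
Why: Copper-catalysed halogen exchange of a vinyl bromide (a Finkelstein-type reaction) should be driven by precipitation of NaBr and gives the iodide needed for fast oxidative addition.

Step 4
Reactants: 5 methyl 2,2-dimethyl-3-oxo-3-[2,3,5,6-tetrafluoro-4-(trifluoromethyl)anilino]propanoate; 7 1-iodo-2-methylprop-1-ene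
Product: 8 methyl (2S)-2,5-dimethyl-2-{[2,3,5,6-tetrafluoro-4-(trifluoromethyl)phenyl]carbamoyl}hex-4-enoate
Conditions: Pd(OAc)2 (10 mol%), ligand A (15 mol%), Ag2CO3 (1.0 equiv), 7 (0.8 equiv), t-AmylOH, 70 °C
Reagents that add atoms: none
Why: Proposed new method: the deprotonated N-aryl amide binds divalent palladium, ligand-assisted concerted metalation–deprotonation of one methyl group gives a five-membered palladacycle, and oxidative addition of 7 to tetravalent palladium, C–C reductive elimination and removal of iodide as AgI close the cycle. The closest known reaction type is the ligand-controlled enantioselective β-C(sp3)–H arylation and alkenylation of gem-dimethyl groups in N-aryl amides that carry an α-hydrogen; new here is the fully substituted α-carbon whose third substituent is an ester. No ring is closed. The new stereocentre C2 is set in the C–H cleavage step by the chiral oxazoline ligand, which meets the ester and the spectator methyl group in different positions of the palladacycle and so selects one enantiotopic methyl group. The step needs methyl-versus-methyl selectivity and mono- over bis-alkenylation: the first is the task of the ligand, the second should follow from 7 being the limiting reagent and from the remaining methyl group of 8 being the one the ligand disfavours. The substrate has no α-hydrogen, no alkene and no other C–H bond within reach of a five-membered palladacycle, so no competing pathway at the substrate is expected.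

Step 5
Reactants: 9 5-bromo-2-methylpent-2-ene
Product: 10 6-methylhept-5-en-1-yne
Conditions: LiC≡CH·H2NCH2CH2NH2 (1.2 equiv), DMSO, 10 → 23 °C
Reagents that add atoms: lithium acetylide ethylenediamine complex, [Li+].[C-]#C.NCCN
Why: SN2 alkylation of lithium acetylide by an unhindered primary bromide in DMSO is a standard terminal alkyne synthesis.

Step 6
Reactants: 10 6-methylhept-5-en-1-yne
Product: 12 (1E)-1-iodo-2,6-dimethylhepta-1,5-diene, via alkenyldimethylalane 11 (not isolated)
Conditions: AlMe3 (2.0 equiv), Cp2ZrCl2 (0.25 equiv), CH2Cl2, 0 → 23 °C; then I2 (1.2 equiv), THF, −30 → 0 °C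
Reagents that add atoms: trimethylaluminium, C[Al](C)C; iodine, II
Why: Zirconium-catalysed syn-methylalumination of the terminal alkyne (Negishi carboalumination) puts the methyl group on the internal carbon, and iodinolysis of the C–Al bond with retention should give the E-iodide only, the remote trisubstituted alkene being inert.

Step 7
Reactants: 8 methyl (2S)-2,5-dimethyl-2-{[2,3,5,6-tetrafluoro-4-(trifluoromethyl)phenyl]carbamoyl}hex-4-enoate; 12 (1E)-1-iodo-2,6-dimethylhepta-1,5-diene
Product: 13 methyl (2R,4E)-5,9-dimethyl-2-(3-methylbut-2-en-1-yl)-2-{[2,3,5,6-tetrafluoro-4-(trifluoromethyl)phenyl]carbamoyl}deca-4,8-dienoate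
Conditions: Pd(OAc)2 (10 mol%), ent-A (15 mol%), Ag2CO3 (1.5 equiv), 12 (2.0 equiv), t-AmylOH, 80 °C
Reagents that add atoms: none
Why: Amide-directed β-methyl C–H alkenylation through the same divalent/tetravalent palladium cycle acts on the only methyl group left, for which the mirror-image ligand is the matched one; no stereocentre is formed, the E-geometry of 12 is retained, and the descriptor changes to R only because geranyl outranks prenyl.

Step 8
Reactants: 13 methyl (2R,4E)-5,9-dimethyl-2-(3-methylbut-2-en-1-yl)-2-{[2,3,5,6-tetrafluoro-4-(trifluoromethyl)phenyl]carbamoyl}deca-4,8-dienoate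
Product: 14 methyl (2R,4E)-2-{(tert-butoxycarbonyl)[2,3,5,6-tetrafluoro-4-(trifluoromethyl)phenyl]carbamoyl}-5,9-dimethyl-2-(3-methylbut-2-en-1-yl)deca-4,8-dienoate
Conditions: Boc2O (3 equiv), DMAP (0.5 equiv), MeCN, 23 → 40 °C
Reagents that add atoms: di-tert-butyl dicarbonate, CC(C)(C)OC(=O)OC(=O)OC(C)(C)C
Why: DMAP-catalysed N-tert-butoxycarbonylation of the acidic anilide N–H should give a twisted imide whose acyl carbonyl is far more electrophilic than the neopentyl-type methyl ester, which fixes the order in which the two malonyl carbonyl groups react.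

Step 9
Reactants: 15 benzoylacetone (1-phenylbutane-1,3-dione); 16 prenyl bromide (1-bromo-3-methylbut-2-ene)
Product: 18 7-methyl-1-phenyloct-6-ene-1,3-dione, via dilithio benzoylacetone 17 (not isolated)
Conditions: LiN(iPr)2 (2.1 equiv), THF, 0 °C; 16 (1.0 equiv), 0 → 23 °C; aq HCl
Reagents that add atoms: none
Why: In β-diketone dianion alkylation the more basic terminal carbanion reacts first, so the prenyl group should enter at the methyl carbon and not at the central carbon.

Step 10
Reactants: 14 methyl (2R,4E)-2-{(tert-butoxycarbonyl)[2,3,5,6-tetrafluoro-4-(trifluoromethyl)phenyl]carbamoyl}-5,9-dimethyl-2-(3-methylbut-2-en-1-yl)deca-4,8-dienoate; 18 7-methyl-1-phenyloct-6-ene-1,3-dione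
Product: 21 kolanone, via dilithio prenylbenzoylacetone 19 (not isolated), via triketo ester 20 (not isolated)
Conditions: 18 (2.2 equiv), LiN(iPr)2 (4.5 equiv), THF, 0 °C; 14 (1.0 equiv), −78 → 0 °C; then 50 °C; 1 M aq HCl, 0 °C
Reagents that add atoms: none
Why: The terminal carbanion of the dianion should acylate at the activated imide carbonyl (β-diketone dianion C-acylation, C2–C3 bond), and the doubly deprotonated triketone then closes the six-membered ring by Dieckmann-type Claisen condensation of C5 onto the methyl ester (C5–C6 bond), helped by the quaternary C1 and driven by formation of the stabilised trione dianion; C1 is not touched and keeps its configuration because only the imide carbon becomes C2.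

Compound list
1 | dimethyl 2,2-dimethylmalonate | COC(=O)C(C)(C)C(=O)OC | starting material
2 | 3-methoxy-2,2-dimethyl-3-oxopropanoic acid | COC(=O)C(C)(C)C(=O)O | intermediate
3 | 2,3,5,6-tetrafluoro-4-(trifluoromethyl)aniline | Nc1c(F)c(F)c(C(F)(F)F)c(F)c1F | starting material
4 | methyl 3-chloro-2,2-dimethyl-3-oxopropanoate | COC(=O)C(C)(C)C(Cl)=O | intermediate (not isolated)
5 | methyl 2,2-dimethyl-3-oxo-3-[2,3,5,6-tetrafluoro-4-(trifluoromethyl)anilino]propanoate | COC(=O)C(C)(C)C(=O)Nc1c(F)c(F)c(C(F)(F)F)c(F)c1F | intermediate
6 | 1-bromo-2-methylprop-1-ene | CC(C)=CBr | starting material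
7 | 1-iodo-2-methylprop-1-ene | CC(C)=CI | intermediate
8 | methyl (2S)-2,5-dimethyl-2-{[2,3,5,6-tetrafluoro-4-(trifluoromethyl)phenyl]carbamoyl}hex-4-enoate | C[C@](C(=O)OC)(CC=C(C)C)C(=O)Nc1c(F)c(F)c(C(F)(F)F)c(F)c1F | intermediate
9 | 5-bromo-2-methylpent-2-ene | CC(C)=CCCBr | starting material
10 | 6-methylhept-5-en-1-yne | CC(C)=CCCC#C | intermediate
11 | [(1E)-2,6-dimethylhepta-1,5-dien-1-yl]dimethylalane | C[Al](C)/C=C(\C)CCC=C(C)C | intermediate (not isolated)
12 | (1E)-1-iodo-2,6-dimethylhepta-1,5-diene | I/C=C(\C)CCC=C(C)C | intermediate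
13 | methyl (2R,4E)-5,9-dimethyl-2-(3-methylbut-2-en-1-yl)-2-{[2,3,5,6-tetrafluoro-4-(trifluoromethyl)phenyl]carbamoyl}deca-4,8-dienoate | CC(C)=CCC/C(C)=C/C[C@@](CC=C(C)C)(C(=O)OC)C(=O)Nc1c(F)c(F)c(C(F)(F)F)c(F)c1F | intermediate
14 | methyl (2R,4E)-2-{(tert-butoxycarbonyl)[2,3,5,6-tetrafluoro-4-(trifluoromethyl)phenyl]carbamoyl}-5,9-dimethyl-2-(3-methylbut-2-en-1-yl)deca-4,8-dienoate | CC(C)=CCC/C(C)=C/C[C@@](CC=C(C)C)(C(=O)OC)C(=O)N(C(=O)OC(C)(C)C)c1c(F)c(F)c(C(F)(F)F)c(F)c1F | intermediate
15 | benzoylacetone (1-phenylbutane-1,3-dione) | CC(=O)CC(=O)c1ccccc1 | starting material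
16 | prenyl bromide (1-bromo-3-methylbut-2-ene) | CC(C)=CCBr | starting material
17 | dilithium dianion of 1-phenylbutane-1,3-dione (drawn as the dicarbanion form) | [Li+].[Li+].[CH2-]C(=O)[CH-]C(=O)c1ccccc1 | intermediate (not isolated)
18 | 7-methyl-1-phenyloct-6-ene-1,3-dione | CC(C)=CCCC(=O)CC(=O)c1ccccc1 | intermediate
19 | dilithium dianion of 7-methyl-1-phenyloct-6-ene-1,3-dione, carbanions at C2 and C4 (drawn as the dicarbanion form) | [Li+].[Li+].CC(C)=CC[CH-]C(=O)[CH-]C(=O)c1ccccc1 | intermediate (not isolated)
20 | methyl (2R)-2-[(2E)-3,7-dimethylocta-2,6-dien-1-yl]-2,4-bis(3-methylbut-2-en-1-yl)-3,5,7-trioxo-7-phenylheptanoate, drawn as its chelated 4-en-5-ol tautomer | CC(C)=CCC/C(C)=C/C[C@@](CC=C(C)C)(C(=O)OC)C(=O)/C(CC=C(C)C)=C(\O)CC(=O)c1ccccc1 | intermediate (not isolated)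
21 | kolanone: (R)-configured at C1; C1 carries (2E)-geranyl and prenyl, C3 prenyl, C5 the benzoyl group, drawn as the enol tautomer with C3=C4–OH and an exocyclic hydroxy(phenyl)methylidene at C5 | CC(C)=CCC/C(C)=C/C[C@]1(CC=C(C)C)C(=O)C(CC=C(C)C)=C(O)/C(=C(\O)c2ccccc2)C1=O | target

Total step count: 10 steps. Longest linear sequence: 6 steps (steps 1, 2, 4, 7, 8, 10).

Steps most likely to fail

Step 4. The ester and the spectator methyl group at the α-carbon differ little in size, so discrimination of the two enantiotopic methyl groups may be weak, and cyclopalladation at the crowded malonamate may be slow. The fallback sets the quaternary centre by known asymmetric phase-transfer alkylation of a mixed malonate, where the chiral ammonium catalyst tells the two different ester groups apart and not the two allyl arms. It sets out from prenyl bromide 16. Commercial mono-tert-butyl malonate and 2,2-diphenylethanol would be coupled (EDC·HCl, DMAP, CH2Cl2) to tert-butyl 2,2-diphenylethyl malonate F1. Alkylation with 16 (NaH, THF, 0 °C) should give the racemic prenylmalonate F2. Geranyl bromide, 50% aq KOH and a binaphthyl-derived N-spiro quaternary ammonium bromide bearing 3,4,5-trifluorophenyl groups in toluene at −40 °C should give the (S)-configured geranyl prenyl diester F3, the catalyst enantiomer being chosen accordingly. The tert-butyl ester would be cleaved without acid stress on the alkenes (TMSOTf, 2,6-lutidine, CH2Cl2, 0 °C) to the (R)-half-ester acid F4. 1-Chloro-N,N,2-trimethylprop-1-en-1-amine in CH2Cl2 would give the acid chloride F5. Addition of F5 to dianion 19 at −78 °C should give the triketo 2,2-diphenylethyl ester F6, and KOtBu in THF would close the ring onto the primary ester. The fallback comes back to the route at 21.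

Step 7. The prenyl double bond of 8 may bind palladium, the amide nitrogen may add across it, or the allylic methylene group may be palladated in place of the methyl group. The fallback exchanges the monodentate anilide for a bidentate auxiliary, for which methyl C–H alkenylation with alkenyl iodides at quaternary centres is well established. It sets out from 8. Boc2O and DMAP in MeCN would give the N-Boc imide F7. 8-Aminoquinoline and LiN(SiMe3)2 in THF should transamidate it to the quinolin-8-yl amide F8. Pd(OAc)2 (10 mol%), AgOAc and 12 in toluene at 90 °C should give the geranylated quinolin-8-yl amide F9. Boc2O and DMAP would then give the N-Boc imide F10, which takes the place of 14 under the conditions of step 10 and gives the same triketo ester. The fallback comes back to the route at 20.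

Step 10. The secondary carbanion may be too hindered to reach the neopentyl-type imide carbon and may instead attack the carbamate carbonyl or displace fluoride on the aryl ring, and ring closure onto the hindered ester may stay incomplete. The fallback uses a primary carbanion and introduces the C3 prenyl group last. It sets out from 14. Dianion 17 (from 15, LiN(iPr)2, THF) would be acylated by 14 at −78 → 0 °C to give methyl (2R)-2-geranyl-2-prenyl-3,5,7-trioxo-7-phenylheptanoate F11. KOtBu in THF should close the ring to (R)-3-desprenylkolanone F12, in which C3 is the only ring carbon still bearing hydrogen. C-Prenylation with 16 (1.0 equiv, aq KOH, 0 °C) should then give the target. The fallback comes back to the route at 21.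

Further compounds
F1 | step 4 | tert-butyl 2,2-diphenylethyl malonate | CC(C)(C)OC(=O)CC(=O)OCC(c1ccccc1)c1ccccc1
F2 | step 4 | tert-butyl 2,2-diphenylethyl 2-(3-methylbut-2-en-1-yl)malonate (racemic) | CC(C)=CCC(C(=O)OC(C)(C)C)C(=O)OCC(c1ccccc1)c1ccccc1
F3 | step 4 | 1-tert-butyl 3-(2,2-diphenylethyl) (2S)-2-[(2E)-3,7-dimethylocta-2,6-dien-1-yl]-2-(3-methylbut-2-en-1-yl)malonate | CC(C)=CCC/C(C)=C/C[C@](C(=O)OCC(c1ccccc1)c1ccccc1)(CC=C(C)C)C(=O)OC(C)(C)C
F4 | step 4 | (2R,4E)-2-[(2,2-diphenylethoxy)carbonyl]-5,9-dimethyl-2-(3-methylbut-2-en-1-yl)deca-4,8-dienoic acid | CC(C)=CCC/C(C)=C/C[C@](C(=O)OCC(c1ccccc1)c1ccccc1)(CC=C(C)C)C(=O)O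
F5 | step 4 | 2,2-diphenylethyl (2S,4E)-2-(chlorocarbonyl)-5,9-dimethyl-2-(3-methylbut-2-en-1-yl)deca-4,8-dienoate | CC(C)=CCC/C(C)=C/C[C@](C(=O)OCC(c1ccccc1)c1ccccc1)(CC=C(C)C)C(Cl)=O
F6 | step 4 | 2,2-diphenylethyl (2R)-2-[(2E)-3,7-dimethylocta-2,6-dien-1-yl]-2,4-bis(3-methylbut-2-en-1-yl)-3,5,7-trioxo-7-phenylheptanoate, drawn as its 4-en-5-ol tautomer | CC(C)=CCC/C(C)=C/C[C@](C(=O)OCC(c1ccccc1)c1ccccc1)(CC=C(C)C)C(=O)/C(CC=C(C)C)=C(\O)CC(=O)c1ccccc1
F7 | step 7 | methyl (2S)-2-{(tert-butoxycarbonyl)[2,3,5,6-tetrafluoro-4-(trifluoromethyl)phenyl]carbamoyl}-2,5-dimethylhex-4-enoate | C[C@](C(=O)OC)(CC=C(C)C)C(=O)N(C(=O)OC(C)(C)C)c1c(F)c(F)c(C(F)(F)F)c(F)c1F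
F8 | step 7 | methyl (2S)-2,5-dimethyl-2-(quinolin-8-ylcarbamoyl)hex-4-enoate | C[C@](C(=O)OC)(CC=C(C)C)C(=O)Nc1cccc2cccnc12
F9 | step 7 | methyl (2R,4E)-5,9-dimethyl-2-(3-methylbut-2-en-1-yl)-2-(quinolin-8-ylcarbamoyl)deca-4,8-dienoate | CC(C)=CCC/C(C)=C/C[C@@](CC=C(C)C)(C(=O)OC)C(=O)Nc1cccc2cccnc12
F10 | step 7 | methyl (2R,4E)-2-[(tert-butoxycarbonyl)(quinolin-8-yl)carbamoyl]-5,9-dimethyl-2-(3-methylbut-2-en-1-yl)deca-4,8-dienoate | CC(C)=CCC/C(C)=C/C[C@@](CC=C(C)C)(C(=O)OC)C(=O)N(C(=O)OC(C)(C)C)c1cccc2cccnc12
F11 | step 10 | methyl (2R)-2-[(2E)-3,7-dimethylocta-2,6-dien-1-yl]-2-(3-methylbut-2-en-1-yl)-3,5,7-trioxo-7-phenylheptanoate | CC(C)=CCC/C(C)=C/C[C@@](CC=C(C)C)(C(=O)OC)C(=O)CC(=O)CC(=O)c1ccccc1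
F12 | step 10 | (R)-3-desprenylkolanone: kolanone with hydrogen in place of the C3 prenyl group, drawn as the matching enol tautomer | CC(C)=CCC/C(C)=C/C[C@]1(CC=C(C)C)C(=O)C=C(O)/C(=C(\O)c2ccccc2)C1=O
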